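**Assumption:** the SMILES is read as (3S)-7-hydroxy-3-(4-hydroxy-2-methoxyphenyl)-6-[(2E)-geranyl]chroman-4-one. The catalyst antipode written in step 7 is taken to give 3S; if a test run shows the opposite sense, its equally available mirror image is used.

## Retrosynthetic overview

1. The target comes from its 7-O-methoxymethyl ether by a final acetal cleavage under non-epimerising conditions.
2. Ring C and the C3 stereocentre are made together: the C4–C3 bond forms by intramolecular 1,6-addition of a chiral-carbene-bound acyl anion (Breslow intermediate of the ring A aldehyde) to a ring B para-quinone methide.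
3. The quinone methide is released in the flask from a 4-silyloxybenzylic acetate by fluoride; that precursor comes from a geranylated salicylaldehyde and a ring B aryl oxirane (phenoxide opening, acetylation in the same flask).
4. The salicylaldehyde comes from 5-bromo-2,4-dihydroxybenzaldehyde (MOM protection, Stille geranylation); the oxirane comes from 4-hydroxy-2-methoxybenzaldehyde (silylation, Corey–Chaykovsky).
5. Ring order: rings A and B are bought as arenes; ring C is the only ring formed, in the key step.

## Route

Step 1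
Reactants: 1 5-bromo-2,4-dihydroxybenzaldehyde
Product: 2 5-bromo-2-hydroxy-4-(methoxymethoxy)benzaldehyde
Conditions: MOMCl (1.1 equiv), K2CO3, acetone, 0 °C to rt
Reagents that add atoms: chloromethyl methyl ether (MOMCl), COCCl
Why: Williamson-type O-alkylation goes selectively at the more acidic 4-OH, because the 2-OH is tied up in a hydrogen bond to the aldehyde.

Step 2
Reactants: 3 geranyl chloride
Product: 4 tributyl[(2E)-3,7-dimethylocta-2,6-dien-1-yl]stannane
Conditions: Bu3SnH, LiN(i-Pr)2, THF, 0 °C; then 3, −78 °C to rt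
Reagents that add atoms: tributyltin hydride, CCCC[SnH](CCCC)CCCC
Why: SN2 alkylation of the stannyl anion by the primary allylic chloride gives the linear allylstannane with the E olefin untouched.

Step 3
Reactants: 2 5-bromo-2-hydroxy-4-(methoxymethoxy)benzaldehyde; 4 tributyl[(2E)-3,7-dimethylocta-2,6-dien-1-yl]stannane
Product: 5 5-[(2E)-3,7-dimethylocta-2,6-dien-1-yl]-2-hydroxy-4-(methoxymethoxy)benzaldehyde
Conditions: Pd(PPh3)4 (5 mol %), DMF (degassed), 95 °C
Reagents that add atoms: none
Why: Migita–Kosugi–Stille coupling (oxidative addition of the aryl bromide to zerovalent palladium, allyl transfer from tin, reductive elimination at the unhindered α-terminus) gives the linear E-geranyl arene, and an allylstannane without Lewis acid does not touch the aldehyde, the free phenol or the MOM ether.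

Step 4
Reactants: 6 4-hydroxy-2-methoxybenzaldehyde
Product: 7 4-[(tert-butyldimethylsilyl)oxy]-2-methoxybenzaldehyde
Conditions: TBSCl, imidazole, DMF, rt
Reagents that add atoms: tert-butyldimethylsilyl chloride (TBSCl), CC(C)(C)[Si](C)(C)Cl
Why: Standard imidazole-promoted O-silylation masks the phenol that will later trigger quinone methide formation.

Step 5
Reactants: 7 4-[(tert-butyldimethylsilyl)oxy]-2-methoxybenzaldehyde
Product: 8 rac-2-{4-[(tert-butyldimethylsilyl)oxy]-2-methoxyphenyl}oxirane
Conditions: Me3SI, NaH, DMSO/THF, 0 °C to rt; filtered through basic alumina and used crude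
Reagents that add atoms: trimethylsulfonium iodide, C[S+](C)C.[I-]
Why: Corey–Chaykovsky epoxidation by the preformed sulfonium ylide gives the terminal epoxide; its stereocentre is racemic, which does not matter because it is erased at the quinone methide stage.

Step 6
Reactants: 5 5-[(2E)-3,7-dimethylocta-2,6-dien-1-yl]-2-hydroxy-4-(methoxymethoxy)benzaldehyde; 8 rac-2-{4-[(tert-butyldimethylsilyl)oxy]-2-methoxyphenyl}oxirane
Product: 10 rac-1-{4-[(tert-butyldimethylsilyl)oxy]-2-methoxyphenyl}-2-{4-[(2E)-3,7-dimethylocta-2,6-dien-1-yl]-2-formyl-5-(methoxymethoxy)phenoxy}ethyl acetate, via secondary benzylic alcohol 9 (not isolated)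
Conditions: Cs2CO3 (0.3 equiv), dry DMF, 70 °C; then Ac2O, Et3N, DMAP (cat.), 0 °C to rt
Reagents that add atoms: acetic anhydride, CC(=O)OC(C)=O
Why: Base-mediated SN2 opening of the epoxide by the salicylaldehyde phenoxide at the terminal carbon gives the β-hydroxy ether, and DMAP-catalysed acylation in the same flask turns the benzylic hydroxyl into the leaving group needed in step 7.

Step 7
Reactants: 10 rac-1-{4-[(tert-butyldimethylsilyl)oxy]-2-methoxyphenyl}-2-{4-[(2E)-3,7-dimethylocta-2,6-dien-1-yl]-2-formyl-5-(methoxymethoxy)phenoxy}ethyl acetate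
Product: 12 (3S)-6-[(2E)-3,7-dimethylocta-2,6-dien-1-yl]-3-(4-hydroxy-2-methoxyphenyl)-7-(methoxymethoxy)chroman-4-one, via para-quinone methide aldehyde 11 (not isolated)
Conditions: (5aR,10bS)-2-(pentafluorophenyl)-5a,10b-dihydro-4H,6H-indeno[2,1-b][1,2,4]triazolo[4,3-d][1,4]oxazin-2-ium tetrafluoroborate (20 mol %), CsOAc (20 mol %), THF (0.01 M), 4 Å MS, 0 °C; then CsF/18-crown-6 (1.1 equiv) in portions over 2 h; AcOH quench at 0 °C
Reagents that add atoms: none
Why: Proposed new method: fluoride removes the TBS group and the phenoxide expels acetate (1,6-elimination) to give the E-quinone methide 11, whose exocyclic carbon sits exactly where the β-carbon sits in the carbene-catalysed intramolecular Stetter reaction of salicylaldehyde ethers; the Breslow intermediate from the aldehyde and the chiral triazolylidene (an acyl anion equivalent) adds 1,6 through a six-membered transition state, rearomatising ring B and releasing the carbene, and the aminoindanol backbone shields one face so that C3 is set as S in the C–C bond-forming event, both enantiomers of 10 converging through achiral 11; the closest known chemistry is the enantioselective intramolecular Stetter reaction to chroman-4-ones, carbene-catalysed intermolecular 1,6-addition of aldehydes to para-quinone methides, and fluoride-triggered quinone methide generation under carbene catalysis; the acetate set free is the only base present after the trigger, which keeps the medium weakly basic and limits epimerisation of C3.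

Step 8
Reactants: 12 (3S)-6-[(2E)-3,7-dimethylocta-2,6-dien-1-yl]-3-(4-hydroxy-2-methoxyphenyl)-7-(methoxymethoxy)chroman-4-one
Product: 13 (3S)-6-[(2E)-3,7-dimethylocta-2,6-dien-1-yl]-7-hydroxy-3-(4-hydroxy-2-methoxyphenyl)chroman-4-one
Conditions: ZnBr2 (1 equiv), n-PrSH (2 equiv), CH2Cl2, 0 °C, 10 min
Reagents that add atoms: none
Why: Lewis-acid-assisted cleavage of the aryl methoxymethyl acetal with thiol capture of the methoxymethyl cation is fast at 0 °C without base or protic acid, so C3 is not enolised and the geranyl chain does not cyclise onto the freed phenol.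

## Compound list

1 | 5-bromo-2,4-dihydroxybenzaldehyde | O=Cc1cc(Br)c(O)cc1O | starting material
2 | 5-bromo-2-hydroxy-4-(methoxymethoxy)benzaldehyde | COCOc1cc(O)c(C=O)cc1Br | intermediate
3 | geranyl chloride, (2E)-1-chloro-3,7-dimethylocta-2,6-diene | ClC/C=C(\C)CCC=C(C)C | starting material
4 | tributyl[(2E)-3,7-dimethylocta-2,6-dien-1-yl]stannane | CCCC[Sn](CCCC)(CCCC)C/C=C(\C)CCC=C(C)C | intermediate
5 | 5-[(2E)-3,7-dimethylocta-2,6-dien-1-yl]-2-hydroxy-4-(methoxymethoxy)benzaldehyde | COCOc1cc(O)c(C=O)cc1C/C=C(\C)CCC=C(C)C | intermediate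
6 | 4-hydroxy-2-methoxybenzaldehyde | COc1cc(O)ccc1C=O | starting material
7 | 4-[(tert-butyldimethylsilyl)oxy]-2-methoxybenzaldehyde | COc1cc(O[Si](C)(C)C(C)(C)C)ccc1C=O | intermediate
8 | rac-2-{4-[(tert-butyldimethylsilyl)oxy]-2-methoxyphenyl}oxirane | COc1cc(O[Si](C)(C)C(C)(C)C)ccc1C1CO1 | intermediate
9 | rac-2-(2-{4-[(tert-butyldimethylsilyl)oxy]-2-methoxyphenyl}-2-hydroxyethoxy)-5-[(2E)-3,7-dimethylocta-2,6-dien-1-yl]-4-(methoxymethoxy)benzaldehyde | COCOc1cc(OCC(O)c2ccc(O[Si](C)(C)C(C)(C)C)cc2OC)c(C=O)cc1C/C=C(\C)CCC=C(C)C | intermediate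
10 | rac-1-{4-[(tert-butyldimethylsilyl)oxy]-2-methoxyphenyl}-2-{4-[(2E)-3,7-dimethylocta-2,6-dien-1-yl]-2-formyl-5-(methoxymethoxy)phenoxy}ethyl acetate | COCOc1cc(OCC(OC(C)=O)c2ccc(O[Si](C)(C)C(C)(C)C)cc2OC)c(C=O)cc1C/C=C(\C)CCC=C(C)C | intermediate
11 | 5-[(2E)-3,7-dimethylocta-2,6-dien-1-yl]-2-[(2E)-2-(2-methoxy-4-oxocyclohexa-2,5-dien-1-ylidene)ethoxy]-4-(methoxymethoxy)benzaldehyde | COCOc1cc(OC/C=C2/C(OC)=CC(=O)C=C2)c(C=O)cc1C/C=C(\C)CCC=C(C)C | intermediate
12 | (3S)-6-[(2E)-3,7-dimethylocta-2,6-dien-1-yl]-3-(4-hydroxy-2-methoxyphenyl)-7-(methoxymethoxy)chroman-4-one | COc1cc(O)ccc1[C@H]1COc2cc(OCOC)c(C/C=C(\C)CCC=C(C)C)cc2C1=O | intermediate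
13 | (3S)-6-[(2E)-3,7-dimethylocta-2,6-dien-1-yl]-7-hydroxy-3-(4-hydroxy-2-methoxyphenyl)chroman-4-one | COc1cc(O)ccc1[C@H]1COc2cc(O)c(C/C=C(\C)CCC=C(C)C)cc2C1=O | target

## Step count and risks

Total steps: 8. Longest linear sequence: 5 (steps 1, 3, 6, 7, 8; the branches through 3 and through 6 are also 5).

**Step 7 (most likely to fail).** The quinone methide can tautomerise to the 4-hydroxystyryl enol ether before it is trapped, the enantioselectivity of a new 1,6-acylation is unproven, and the 3-aryl ketone can epimerise if the medium becomes basic. Fallback: setting out from 10, the cyclisation is run without stereocontrol using an achiral carbene (3-benzyl-5-(2-hydroxyethyl)-4-methylthiazolium chloride, CsF/18-crown-6, THF) to give the racemic 7-O-methoxymethyl isoflavanone F1. Asymmetric transfer hydrogenation under dynamic kinetic resolution (RuCl(p-cymene)[(S,S)-TsDPEN], HCO2H/Et3N, rt; mirror-image catalyst if the sense is opposite) epimerises C3 through the enol while reducing one enantiomer, giving the cis-(3S,4S)-isoflavan-4-ol F2. Neutral oxidation of its benzylic alcohol with MnO2 in CH2Cl2 returns to the route at 12.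

**Step 6.** The electron-rich styrene oxide 8 may rearrange to the arylacetaldehyde, open at the benzylic carbon, or lose its silyl group under carbonate at 70 °C. Fallback: setting out from 7, Wittig methylenation (Ph3PCH3Br, KOt-Bu, THF) gives the styrene F3. Markovnikov bromo-acetoxylation (NBS, AcOH, rt) gives the racemic bromo acetate F4, with the acetate already at the benzylic carbon. Alkylation of the phenol of 5 with F4 (K2CO3, DMF, rt) returns to the route at 10 without any epoxide.

**Step 3.** Oxidative addition to the electron-rich bromide may be slow, and allyl transfer can give some γ-coupled (branched) product or erode the E geometry. Fallback: setting out from 2, Miyaura borylation (B2pin2, Pd(dppf)Cl2, KOAc, dioxane, 80 °C) gives the aryl pinacol boronate F5. Suzuki-type allyl–aryl coupling of F5 with geranyl chloride 3 (Pd(PPh3)4, K2CO3, THF/H2O, 60 °C) proceeds through a π-allyl complex that couples at the unhindered terminus and returns to the route at 5, with the polarity of the two partners exchanged.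

## Further compounds

F1 | step 7 | rac-6-[(2E)-3,7-dimethylocta-2,6-dien-1-yl]-3-(4-hydroxy-2-methoxyphenyl)-7-(methoxymethoxy)chroman-4-one | COc1cc(O)ccc1C1COc2cc(OCOC)c(C/C=C(\C)CCC=C(C)C)cc2C1=O
F2 | step 7 | (3S,4S)-6-[(2E)-3,7-dimethylocta-2,6-dien-1-yl]-3-(4-hydroxy-2-methoxyphenyl)-7-(methoxymethoxy)chroman-4-ol (cis) | COc1cc(O)ccc1[C@H]1COc2cc(OCOC)c(C/C=C(\C)CCC=C(C)C)cc2[C@H]1O
F3 | step 6 | tert-butyl(4-ethenyl-3-methoxyphenoxy)dimethylsilane | COc1cc(O[Si](C)(C)C(C)(C)C)ccc1C=C
F4 | step 6 | rac-2-bromo-1-{4-[(tert-butyldimethylsilyl)oxy]-2-methoxyphenyl}ethyl acetate | COc1cc(O[Si](C)(C)C(C)(C)C)ccc1C(OC(C)=O)CBr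
F5 | step 3 | 2-hydroxy-4-(methoxymethoxy)-5-(4,4,5,5-tetramethyl-1,3,2-dioxaborolan-2-yl)benzaldehyde | COCOc1cc(O)c(C=O)cc1B1OC(C)(C)C(C)(C)O1
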